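**Plan**
- Retrosynthesis: the two benzyl ethers and the two peri (C5) methyl ethers come off last. The pyranone of the 6-methyl-7-methoxy flavone is then cut at O1–C2 and C2–C3, giving benzoic acid 15 and acetophenone 20.
- The aryl–CO2H bond of 15 goes back to an aryl bromide. The apigenin pyranone is cut the same way (O1–C2, C2–C3), then the acetyl–C4a bond.
- Last cut is C7–C8 of the apigenin ring A. This ring is a phloroglucinol whose C8 carries ring B of the other flavone, so C8 can begin as the benzylic CH2 of an arylacetyl triketide stored as 4-methoxy-2-pyrone 6, with C7 as its lactone carbonyl.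
- Forward: 2-pyrone ring (steps 1–3), carbocyclic ring A by pyrone-to-phloroglucinol isomerisation (step 4), apigenin pyranone (steps 5–7), carboxyl group (step 8), second pyranone (steps 9–11), deprotection (step 12).
- Stereochemistry: the target has no stereocentre, so nothing has to be set.

Key step: step 4

Assumption: the SMILES fixes no configuration about the hindered biaryl axis, so none is controlled; (5-bromo-2-methoxyphenyl)acetic acid and 4-(benzyloxy)benzoyl chloride are taken as catalogue compounds (otherwise one step each, from 2-methoxyphenylacetic acid with Br2/AcOH and from 4-(benzyloxy)benzoic acid with (COCl)2).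

**Route**

Step 1
Reactants: 1 (5-bromo-2-methoxyphenyl)acetic acid; 2 methyl acetoacetate
Product: 4 methyl 6-(5-bromo-2-methoxyphenyl)-3,5-dioxohexanoate, via acyl imidazolide 3 (not isolated)
Conditions: 1, carbonyldiimidazole, THF, 25 °C; added to 2 (2.5 equiv) pretreated with LiN(iPr)2 (5 equiv), THF, 0 °C; −78 → 0 °C; aq. HCl
Reagents that add atoms: none
Why: Claisen-type acylation of the methyl acetoacetate dianion at its terminal carbon by an acyl imidazolide is a standard entry to 3,5-dioxo esters, and the excess dianion absorbs proton transfer to the acidic product and to the enolisable acyl donor.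

Step 2
Reactants: 4 methyl 6-(5-bromo-2-methoxyphenyl)-3,5-dioxohexanoate
Product: 5 6-(5-bromo-2-methoxybenzyl)-4-hydroxy-2H-pyran-2-one
Conditions: 1,8-diazabicyclo[5.4.0]undec-7-ene (1.5 equiv), toluene, 80 °C; aq. HCl
Reagents that add atoms: none
Why: Base-mediated lactonisation of a 3,5-dioxo ester, in which the C5 enolate oxygen of the monoanion attacks the ester and methanol is lost, should give the 4-hydroxy-2-pyrone because carbon cyclisation would need a polyanion that an amidine base cannot form.

Step 3
Reactants: 5 6-(5-bromo-2-methoxybenzyl)-4-hydroxy-2H-pyran-2-one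
Product: 6 6-(5-bromo-2-methoxybenzyl)-4-methoxy-2H-pyran-2-one
Conditions: Me2SO4 (1.2 equiv), K2CO3, acetone, 56 °C
Reagents that add atoms: dimethyl sulfate, COS(=O)(=O)OC
Why: O-Alkylation of the vinylogous acid with dimethyl sulfate and carbonate is the usual route to 4-methoxy-2-pyrones and installs the oxygen substituent that becomes the C5 ether of the apigenin unit.

Step 4
Reactants: 6 6-(5-bromo-2-methoxybenzyl)-4-methoxy-2H-pyran-2-one
Product: 8 2-(5-bromo-2-methoxyphenyl)-5-methoxybenzene-1,3-diol, via ring-opened keto ester 7 (not isolated)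
Conditions: NaOMe (5 equiv), MeOH, N2, 65–100 °C (sealed tube); then aq. HCl
Reagents that add atoms: none
Why: Methoxide adds to the lactone carbonyl of 6 and opens the ring to keto ester 7, whose (E) enol ether (the former ring double bond) holds the ester and the keto-methylene arm cis; the benzylic carbanion, stabilised by ketone and aryl ring, then attacks the ester carbonyl, methoxide leaves and the dienone enolises to the arene, which forms C7–C8 of the future apigenin ring A. The closest known reaction is the alkoxide-induced isomerisation of 4-methoxy-6-methyl-2-pyrone to phloroglucinol monomethyl ether, a polyketide-type Claisen (Dieckmann) cyclisation, and it should run under milder conditions here because the nucleophilic carbon is benzylic. The carbocycle closes in a 6-(enolendo)-exo-trig mode. No stereocentre is formed. The step needs C-acylation at the benzylic carbon to win over relactonisation through oxygen and over retro-Claisen cleavage; ring opening and O-closure are reversible, whereas the C-closure ends in an aromatic phenoxide and is not. The product is symmetric about the aryl axis with its single ether para to the aryl group, which later forces the 8-aryl flavone.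

Step 5
Reactants: 8 2-(5-bromo-2-methoxyphenyl)-5-methoxybenzene-1,3-diol
Product: 10 1-[3-(5-bromo-2-methoxyphenyl)-2,4-dihydroxy-6-methoxyphenyl]ethan-1-one, via ketiminium chloride 9 (not isolated)
Conditions: MeCN, HCl (g), ZnCl2, Et2O, 0 °C; then H2O, 100 °C
Reagents that add atoms: acetonitrile, CC#N; water, O
Why: In this Houben–Hoesch acylation the nitrilium species attacks the ring carbon ortho or para to all three oxygens (positions 4 and 6 are equivalent by the symmetry of 8), the precipitating ketiminium salt stops a second acylation, and the bromoanisole ring is far less nucleophilic.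

Step 6
Reactants: 10 1-[3-(5-bromo-2-methoxyphenyl)-2,4-dihydroxy-6-methoxyphenyl]ethan-1-one
Product: 11 1-[4-(benzyloxy)-3-(5-bromo-2-methoxyphenyl)-2-hydroxy-6-methoxyphenyl]ethan-1-one
Conditions: BnBr (1.05 equiv), K2CO3, acetone, 56 °C
Reagents that add atoms: benzyl bromide, BrCc1ccccc1
Why: Williamson etherification under mild carbonate conditions should take the more acidic hydroxyl para to the acetyl group and leave the hydrogen-bonded ortho hydroxyl free for the ring closure.

Step 7
Reactants: 11 1-[4-(benzyloxy)-3-(5-bromo-2-methoxyphenyl)-2-hydroxy-6-methoxyphenyl]ethan-1-one; 12 4-(benzyloxy)benzoyl chloride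
Product: 14 7-(benzyloxy)-2-[4-(benzyloxy)phenyl]-8-(5-bromo-2-methoxyphenyl)-5-methoxy-4H-chromen-4-one, via diketone 13 (not isolated)
Conditions: LiN(SiMe3)2 (3.2 equiv), THF, −78 → −10 °C; 12, −78 → 25 °C; aq. NH4Cl; crude in AcOH, H2SO4 (cat.), 80 °C
Reagents that add atoms: none
Why: In this lithium-dianion variant of the Baker–Venkataraman flavone synthesis the enolate is C-aroylated by 12 (any O-aroyl ester rearranges under the excess base), and acid-catalysed cyclodehydration through the only free hydroxyl, the one next to the aryl group, can give only the 8-aryl flavone.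

Step 8
Reactants: 14 7-(benzyloxy)-2-[4-(benzyloxy)phenyl]-8-(5-bromo-2-methoxyphenyl)-5-methoxy-4H-chromen-4-one
Product: 15 3-{7-(benzyloxy)-2-[4-(benzyloxy)phenyl]-5-methoxy-4-oxo-4H-chromen-8-yl}-4-methoxybenzoic acid
Conditions: Pd(OAc)2 (5 mol %), Xantphos (6 mol %), CO (1 atm), Et3N, H2O, DMF, 90 °C; aq. HCl
Reagents that add atoms: carbon monoxide, [C-]#[O+]; water, O
Why: Palladium-catalysed hydroxycarbonylation of an aryl bromide (oxidative addition to zerovalent palladium, CO insertion, hydrolysis of the acylpalladium species) should proceed at the unhindered C–Br bond, with benzyl ethers and the flavone inert.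

Step 9
Reactants: 16 2,6-dimethoxytoluene
Product: 18 3,5-dimethoxy-4-methylphenol, via arylboronate 17 (not isolated)
Conditions: [Ir(OMe)(cod)]2 (1.5 mol %), 4,4′-di-tert-butyl-2,2′-bipyridine (3 mol %), B2pin2 (0.6 equiv), THF, 80 °C; then H2O2 (30 % aq.), NaOH, THF/H2O, 0 → 25 °C
Reagents that add atoms: hydrogen peroxide, OO
Why: The arene carries only two of the three oxygens that ring A of the second flavone needs, and iridium-catalysed C–H borylation is sterically directed to C4, the only C–H bond without an ortho substituent, after which alkaline peroxide oxidation of the C–B bond gives the phenol.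

Step 10
Reactants: 18 3,5-dimethoxy-4-methylphenol
Product: 20 1-(6-hydroxy-2,4-dimethoxy-3-methylphenyl)ethan-1-one, via difluoroboron chelate 19 (not isolated)
Conditions: AcOH, BF3·OEt2 (3 equiv), 90 °C; then MeOH/H2O, 60 °C
Reagents that add atoms: acetic acid, CC(=O)O
Why: BF3-mediated Friedel–Crafts acetylation ortho to the phenol (para is blocked by methyl and the two ortho carbons are equivalent) should give a single acetophenone, held as its difluoroboron chelate so that a second acylation is suppressed, with the methyl group placed for a 6-methyl flavone.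

Step 11
Reactants: 15 3-{7-(benzyloxy)-2-[4-(benzyloxy)phenyl]-5-methoxy-4-oxo-4H-chromen-8-yl}-4-methoxybenzoic acid; 20 1-(6-hydroxy-2,4-dimethoxy-3-methylphenyl)ethan-1-one
Product: 23 7-(benzyloxy)-2-[4-(benzyloxy)phenyl]-8-[5-(5,7-dimethoxy-6-methyl-4-oxo-4H-chromen-2-yl)-2-methoxyphenyl]-5-methoxy-4H-chromen-4-one, via acid chloride 21 (not isolated), via diketone 22 (not isolated)
Conditions: 15, (COCl)2, DMF (cat.), CH2Cl2, 0 → 25 °C, evaporate; 20 (1.5 equiv), LiN(SiMe3)2 (4.5 equiv), THF, −78 °C, then 21, −78 → 25 °C; aq. NH4Cl; crude in AcOH, H2SO4 (cat.), 80 °C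
Reagents that add atoms: none
Why: The same C-aroylation and cyclodehydration sequence as in step 7 is used, with the acid chloride of 15 as electrophile at −78 °C where its flavone carbonyl is not attacked, and ring closure through the only hydroxyl of 20 places the methyl group at C6.

Step 12
Reactants: 23 7-(benzyloxy)-2-[4-(benzyloxy)phenyl]-8-[5-(5,7-dimethoxy-6-methyl-4-oxo-4H-chromen-2-yl)-2-methoxyphenyl]-5-methoxy-4H-chromen-4-one
Product: 24 Taiwanhomoflavone A
Conditions: BCl3 (10 equiv), pentamethylbenzene (8 equiv), CH2Cl2, −78 → 25 °C; MeOH, then aq. HCl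
Reagents that add atoms: none
Why: BCl3 cleaves the two benzyl ethers (pentamethylbenzene traps the benzyl cations) and, through six-membered boron chelates with the C4 carbonyls, removes only the two peri methyl ethers, a known selective 5-O-demethylation of flavones, while the 7-OMe and 4′-OMe groups cannot chelate and should survive.

**Compound list**

1 | (5-bromo-2-methoxyphenyl)acetic acid | COc1ccc(Br)cc1CC(=O)O | starting material
2 | methyl acetoacetate | COC(=O)CC(C)=O | starting material
3 | 1-[(5-bromo-2-methoxyphenyl)acetyl]-1H-imidazole | COc1ccc(Br)cc1CC(=O)n1ccnc1 | intermediate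
4 | methyl 6-(5-bromo-2-methoxyphenyl)-3,5-dioxohexanoate | COC(=O)CC(=O)CC(=O)Cc1cc(Br)ccc1OC | intermediate
5 | 6-(5-bromo-2-methoxybenzyl)-4-hydroxy-2H-pyran-2-one | COc1ccc(Br)cc1Cc1cc(O)cc(=O)o1 | intermediate
6 | 6-(5-bromo-2-methoxybenzyl)-4-methoxy-2H-pyran-2-one | COc1cc(Cc2cc(Br)ccc2OC)oc(=O)c1 | intermediate
7 | methyl (2E)-6-(5-bromo-2-methoxyphenyl)-3-methoxy-5-oxohex-2-enoate (ester and keto-methylene arm cis) | COC(=O)/C=C(/OC)CC(=O)Cc1cc(Br)ccc1OC | intermediate
8 | 2-(5-bromo-2-methoxyphenyl)-5-methoxybenzene-1,3-diol | COc1cc(O)c(-c2cc(Br)ccc2OC)c(O)c1 | intermediate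
9 | 1-[3-(5-bromo-2-methoxyphenyl)-2,4-dihydroxy-6-methoxyphenyl]ethan-1-iminium chloride | CC(=[NH2+])c1c(OC)cc(O)c(-c2cc(Br)ccc2OC)c1O.[Cl-] | intermediate
10 | 1-[3-(5-bromo-2-methoxyphenyl)-2,4-dihydroxy-6-methoxyphenyl]ethan-1-one | CC(=O)c1c(OC)cc(O)c(-c2cc(Br)ccc2OC)c1O | intermediate
11 | 1-[4-(benzyloxy)-3-(5-bromo-2-methoxyphenyl)-2-hydroxy-6-methoxyphenyl]ethan-1-one | CC(=O)c1c(OC)cc(OCc2ccccc2)c(-c2cc(Br)ccc2OC)c1O | intermediate
12 | 4-(benzyloxy)benzoyl chloride | O=C(Cl)c1ccc(OCc2ccccc2)cc1 | starting material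
13 | 1-[4-(benzyloxy)-3-(5-bromo-2-methoxyphenyl)-2-hydroxy-6-methoxyphenyl]-3-[4-(benzyloxy)phenyl]propane-1,3-dione | COc1cc(OCc2ccccc2)c(-c2cc(Br)ccc2OC)c(O)c1C(=O)CC(=O)c1ccc(OCc2ccccc2)cc1 | intermediate
14 | 7-(benzyloxy)-2-[4-(benzyloxy)phenyl]-8-(5-bromo-2-methoxyphenyl)-5-methoxy-4H-chromen-4-one | COc1cc(OCc2ccccc2)c(-c2cc(Br)ccc2OC)c2oc(-c3ccc(OCc4ccccc4)cc3)cc(=O)c12 | intermediate
15 | 3-{7-(benzyloxy)-2-[4-(benzyloxy)phenyl]-5-methoxy-4-oxo-4H-chromen-8-yl}-4-methoxybenzoic acid | COc1cc(OCc2ccccc2)c(-c2cc(C(=O)O)ccc2OC)c2oc(-c3ccc(OCc4ccccc4)cc3)cc(=O)c12 | intermediate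
16 | 2,6-dimethoxytoluene (1,3-dimethoxy-2-methylbenzene) | Cc1c(OC)cccc1OC | starting material
17 | 2-(3,5-dimethoxy-4-methylphenyl)-4,4,5,5-tetramethyl-1,3,2-dioxaborolane | Cc1c(OC)cc(B2OC(C)(C)C(C)(C)O2)cc1OC | intermediate
18 | 3,5-dimethoxy-4-methylphenol | Cc1c(OC)cc(O)cc1OC | intermediate
19 | difluoroboron chelate of 20 (BF2 bridging the phenolic and the carbonyl oxygen; 2,2-difluoro-5,7-dimethoxy-4,6-dimethyl-1,3,2-benzodioxaborinine) | CC1=[O+][B-](F)(F)Oc2cc(OC)c(C)c(OC)c12 | intermediate
20 | 1-(6-hydroxy-2,4-dimethoxy-3-methylphenyl)ethan-1-one | CC(=O)c1c(O)cc(OC)c(C)c1OC | intermediate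
21 | 3-{7-(benzyloxy)-2-[4-(benzyloxy)phenyl]-5-methoxy-4-oxo-4H-chromen-8-yl}-4-methoxybenzoyl chloride | COc1cc(OCc2ccccc2)c(-c2cc(C(=O)Cl)ccc2OC)c2oc(-c3ccc(OCc4ccccc4)cc3)cc(=O)c12 | intermediate
22 | 1-(6-hydroxy-2,4-dimethoxy-3-methylphenyl)-3-(3-{7-(benzyloxy)-2-[4-(benzyloxy)phenyl]-5-methoxy-4-oxo-4H-chromen-8-yl}-4-methoxyphenyl)propane-1,3-dione | COc1cc(O)c(C(=O)CC(=O)c2ccc(OC)c(-c3c(OCc4ccccc4)cc(OC)c4c(=O)cc(-c5ccc(OCc6ccccc6)cc5)oc34)c2)c(OC)c1C | intermediate
23 | 7-(benzyloxy)-2-[4-(benzyloxy)phenyl]-8-[5-(5,7-dimethoxy-6-methyl-4-oxo-4H-chromen-2-yl)-2-methoxyphenyl]-5-methoxy-4H-chromen-4-one | COc1ccc(-c2cc(=O)c3c(OC)c(C)c(OC)cc3o2)cc1-c1c(OCc2ccccc2)cc(OC)c2c(=O)cc(-c3ccc(OCc4ccccc4)cc3)oc12 | intermediate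
24 | Taiwanhomoflavone A, 5,7-dihydroxy-8-[5-(5-hydroxy-7-methoxy-6-methyl-4-oxo-4H-chromen-2-yl)-2-methoxyphenyl]-2-(4-hydroxyphenyl)-4H-chromen-4-one | COc1ccc(-c2cc(=O)c3c(O)c(C)c(OC)cc3o2)cc1-c1c(O)cc(O)c2c(=O)cc(-c3ccc(O)cc3)oc12 | target

**Totals**

Total step count: 12. Longest linear sequence: 10 steps (steps 1–8, 11, 12); steps 9–10 form the side branch to 20.

**Steps most likely to fail**

1. Step 4. The opened ester 7 may be saponified, cleaved by retro-Claisen attack of methoxide on the ketone, or simply reclose to 6 faster than its benzylic carbanion acylates. The fallback sets out from 6 and returns at 8. It splits the isomerisation into two separate operations with a different enolate regime. Pyrone 6 is ring-opened with Mg(OMe)2 in MeOH at 25 °C, where magnesium chelation should hold the open β-methoxy enoate, and 7 is isolated. Then 7 is cyclised as its preformed enolate under aprotic, irreversible Dieckmann conditions (KOtBu, 2.2 equiv, THF, −78 → 25 °C), with no nucleophilic alkoxide solvent present, and acidified to 8. It makes no compound outside the list (F0).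

2. Step 1. Proton transfer from the enolisable arylacetyl imidazolide to the dianion (ketene formation, self-condensation) may outrun C-acylation. The fallback sets out from 1 and 2 and returns at 4. It replaces the strongly basic dianion by a neutral Mukaiyama-type acylation of a bis-silyl dienol ether. Acid 1 is converted with (COCl)2 and DMF (cat.) into (5-bromo-2-methoxyphenyl)acetyl chloride F1. Ester 2 is silylated with Me3SiCl/Et3N to methyl 3-(trimethylsilyloxy)but-2-enoate F2 (E/Z mixture, geometry of no consequence), and then with LiN(iPr)2/Me3SiCl to 1-methoxy-1,3-bis(trimethylsilyloxy)buta-1,3-diene F3. F1 and F3 are combined in CH2Cl2 at −78 → 25 °C and hydrolysed on work-up, which should give 4 by attack of the terminal diene carbon on the acid chloride.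

3. Step 12. Four cleavages must occur while two methyl ethers survive. Possible failures are over-demethylation of the 7-OMe or 4′-OMe groups, incomplete cleavage of the hindered C5 ether next to the C6 methyl group, and Friedel–Crafts benzylation of the electron-rich C6 position of the apigenin ring. The fallback sets out from 23 and returns at 24. It separates the two kinds of cleavage. Hydrogenolysis (H2 1 atm, Pd/C, THF/MeOH, 25 °C) removes only the benzyl groups without generating benzyl cations and gives 7-hydroxy-2-(4-hydroxyphenyl)-8-[5-(5,7-dimethoxy-6-methyl-4-oxo-4H-chromen-2-yl)-2-methoxyphenyl]-5-methoxy-4H-chromen-4-one F4. Chelation-controlled peri demethylation (BCl3, CH2Cl2, 0 °C, or AlCl3 in MeCN) then removes the two C5 methyl ethers to give 24.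

**Further compounds**

F0 | step 4 | none | none
F1 | step 1 | (5-bromo-2-methoxyphenyl)acetyl chloride | COc1ccc(Br)cc1CC(=O)Cl
F2 | step 1 | methyl 3-(trimethylsilyloxy)but-2-enoate (E/Z mixture) | COC(=O)C=C(C)O[Si](C)(C)C
F3 | step 1 | 1-methoxy-1,3-bis(trimethylsilyloxy)buta-1,3-diene | COC(O[Si](C)(C)C)=CC(=C)O[Si](C)(C)C
F4 | step 12 | 7-hydroxy-2-(4-hydroxyphenyl)-8-[5-(5,7-dimethoxy-6-methyl-4-oxo-4H-chromen-2-yl)-2-methoxyphenyl]-5-methoxy-4H-chromen-4-one | COc1ccc(-c2cc(=O)c3c(OC)c(C)c(OC)cc3o2)cc1-c1c(O)cc(OC)c2c(=O)cc(-c3ccc(O)cc3)oc12
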